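**Plan**

1. Retrosynthesis (germacrane numbering): the O8 methacrylate and O9 acetate are removed first, then the ten-membered carbocycle is cut at C7–C8.
2. Enabling feature: the exocyclic C11=C13 methylene of the lactone, C7 and the C8 carbinol form a homoallylic alcohol spanning the lactone ring and the ten-membered ring. This is the retron of a carbonyl allylation, so the lactone can carry its own nucleophile as a 3-(bromomethyl)butenolide (C13–Br, C7=C11) tethered to a C8 aldehyde.
3. Further cuts: C7=C11 (ring-closing metathesis), C6–C7 (vinyl addition to a C6 enal), the C4–C5 epoxide oxygen, C1=C10 (aldol, elimination) and C9–C10 (Mukaiyama aldol); C1–C6 come from geranyl acetate.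
4. Forward: chain assembly, then the epoxide ring, then the butenolide ring, and last the ten-membered ring by intramolecular allylation mediated by divalent chromium, followed by the two acylations.
5. Stereochemistry: C9 from a catalytic asymmetric aldol, C6 from a catalytic asymmetric vinyl transfer, C4/C5 relayed from C6 by hydroxyl-directed epoxidation, C7/C8 from C6 and the chair transition state of the ring closure; C1=C10 geometry from E1cB elimination, the trans epoxide geometry from the (E)-alkene of geranyl acetate.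

Key step: step 14

Remark: positions are given in germacrane numbering (ring C1–C10; lactone C6–O–C12(=O)–C11(=C13)–C7; ester carbon C14 on C10). Aldehyde 4 and ketene acetal 5 are taken as purchasable.

**Route**

Step 1
Reactants: 1 geranyl acetate
Product: 3 (E)-3-methyl-6-oxohex-2-en-1-yl acetate, via secondary ozonide 2 (not isolated)
Conditions: O3 (1 equiv, Sudan red 7B indicator), CH2Cl2, −78 °C; then Me2S, −78 °C to rt
Reagents that add atoms: ozone, [O-][O+]=O
Why: Chemoselective ozonolysis with reductive work-up: the electron-rich terminal trisubstituted alkene should react well before the alkene deactivated by the allylic acetate, Me2S reduces ozonide 2 to the aldehyde, and the (E)-alkene that becomes C4=C5 is untouched.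

Step 2
Reactants: 4 2-((4-methoxybenzyl)oxy)acetaldehyde; 5 1-methoxy-1-(trimethylsilyloxy)ethene
Product: 7 methyl (R)-3-hydroxy-4-((4-methoxybenzyl)oxy)butanoate, via trimethylsilyl ether 6 (not isolated)
Conditions: [Cu((R,R)-Ph-pybox)](SbF6)2 (2 mol %), CH2Cl2, −78 °C; then 1 M HCl, THF, 0 °C
Reagents that add atoms: none
Why: Catalytic enantioselective Mukaiyama aldol addition: the alkoxyacetaldehyde chelates the chiral divalent copper Lewis acid through its carbonyl and ether oxygens, one aldehyde face is shielded by a ligand phenyl group, and with the (R,R)-ligand the silyl ketene acetal should add to give the (R)-carbinol (C9); acid hydrolysis of 6 frees the alcohol.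

Step 3
Reactants: 7 methyl (R)-3-hydroxy-4-((4-methoxybenzyl)oxy)butanoate
Product: 8 methyl (R)-3-((tert-butyldimethylsilyl)oxy)-4-((4-methoxybenzyl)oxy)butanoate
Conditions: TBSCl, imidazole, DMF, rt
Reagents that add atoms: tert-butyldimethylsilyl chloride, CC(C)(C)[Si](C)(C)Cl
Why: Standard imidazole-promoted silylation of a secondary alcohol; the stereocenter is not touched.

Step 4
Reactants: 8 methyl (R)-3-((tert-butyldimethylsilyl)oxy)-4-((4-methoxybenzyl)oxy)butanoate; 3 (E)-3-methyl-6-oxohex-2-en-1-yl acetate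
Product: 10 methyl (6E)-8-acetoxy-2-[(1R)-1-((tert-butyldimethylsilyl)oxy)-2-((4-methoxybenzyl)oxy)ethyl]-3-hydroxy-6-methyloct-6-enoate (mixture at C2 and C3 of the chain), via lithium enolate 9 (not isolated)
Conditions: LiN(iPr)2 (1.05 equiv), THF, −78 °C; then 3, −78 °C; AcOH quench at −78 °C
Reagents that add atoms: none
Why: Aldol addition of a lithium ester enolate to an aldehyde at −78 °C, where β-elimination of the silyloxy group is slow and the acetate is not attacked; the two new centers (C10, C1) need no control because both become sp2 in step 5.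

Step 5
Reactants: 10 the aldol adduct
Product: 12 methyl (2E,6E)-8-acetoxy-2-[(1R)-1-((tert-butyldimethylsilyl)oxy)-2-((4-methoxybenzyl)oxy)ethyl]-6-methylocta-2,6-dienoate, via mesylate 11 (not isolated)
Conditions: MsCl, Et3N, CH2Cl2, 0 °C; then DBU, rt
Reagents that add atoms: none
Why: Mesylation followed by E1cB elimination through the ester enolate expels the mesylate and not the poorer silyloxy leaving group, and should favor the (E)-enoate (C2 trans to CO2Me, cis to C9) as the less strained trisubstituted alkene.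

Step 6
Reactants: 12 the acetoxy dienoate
Product: 13 methyl (2E,6E)-2-[(1R)-1-((tert-butyldimethylsilyl)oxy)-2-((4-methoxybenzyl)oxy)ethyl]-8-hydroxy-6-methylocta-2,6-dienoate
Conditions: K2CO3 (0.2 equiv), MeOH, 0 °C
Reagents that add atoms: none
Why: Base-catalyzed transesterification (methanolysis) removes the allylic acetate selectively, since exchange at the methyl ester is degenerate and the silyl and PMB ethers are stable to K2CO3 in methanol.

Step 7
Reactants: 13 the allylic alcohol
Product: 14 methyl (2E,6E)-2-[(1R)-1-((tert-butyldimethylsilyl)oxy)-2-((4-methoxybenzyl)oxy)ethyl]-6-methyl-8-oxoocta-2,6-dienoate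
Conditions: MnO2 (activated, excess), CH2Cl2, rt
Reagents that add atoms: none
Why: MnO2 oxidation is selective for the allylic alcohol and should give the (E)-enal without isomerization.

Step 8
Reactants: 14 the enal
Product: 15 methyl (2E,6E,8S)-2-[(1R)-1-((tert-butyldimethylsilyl)oxy)-2-((4-methoxybenzyl)oxy)ethyl]-8-hydroxy-6-methyldeca-2,6,9-trienoate
Conditions: (CH2=CH)2Zn (from CH2=CHMgBr and ZnCl2, magnesium salts removed with 1,4-dioxane), (−)-DAIB (10 mol %), toluene/Et2O, −20 to 0 °C; aq. NH4Cl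
Reagents that add atoms: divinylzinc, C=C[Zn]C=C
Why: Amino alcohol-catalyzed enantioselective addition of an organozinc to an aldehyde: the DAIB–zinc chelate should deliver the vinyl group to the Si face of the enal as it does for dialkylzincs, which sets (S)-C6, and the esters are inert to vinylzinc.

Step 9
Reactants: 15 the bis-allylic alcohol
Product: 16 methyl (2E)-2-[(1R)-1-((tert-butyldimethylsilyl)oxy)-2-((4-methoxybenzyl)oxy)ethyl]-5-[(2R,3R)-3-[(1S)-1-hydroxyprop-2-en-1-yl]-2-methyloxiran-2-yl]pent-2-enoate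
Conditions: mCPBA, NaHCO3, CH2Cl2, 0 °C
Reagents that add atoms: meta-chloroperoxybenzoic acid, OOC(=O)c1cccc(Cl)c1
Why: Hydroxyl-directed Prilezhaev epoxidation: allylic 1,3-strain from the C4 methyl group (cis to the carbinol carbon) holds the carbinol hydrogen in the alkene plane, the hydrogen-bonded peracid delivers oxygen syn to OH to give the threo (4R,5R) epoxide, and the trisubstituted alkene is far more nucleophilic than the vinyl group or the enoate.

Step 10
Reactants: 16 the epoxy alcohol; 17 2-(bromomethyl)acrylic acid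
Product: 19 methyl (2E)-5-[(2R,3R)-3-[(1S)-1-((2-(bromomethyl)acryloyl)oxy)prop-2-en-1-yl]-2-methyloxiran-2-yl]-2-[(1R)-1-((tert-butyldimethylsilyl)oxy)-2-((4-methoxybenzyl)oxy)ethyl]pent-2-enoate, via O-acylisourea 18 (not isolated)
Conditions: N,N′-diisopropylcarbodiimide, DMAP (5 mol %), CH2Cl2, −10 to 0 °C
Reagents that add atoms: none
Why: Steglich esterification acylates the C6 hydroxyl with retention, and low temperature with little DMAP limits attack on the allylic bromide.

Step 11
Reactants: 19 the bromomethylacrylate ester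
Product: 20 methyl (2E)-5-[(2R,3R)-3-[(2S)-4-(bromomethyl)-5-oxo-2,5-dihydrofuran-2-yl]-2-methyloxiran-2-yl]-2-[(1R)-1-((tert-butyldimethylsilyl)oxy)-2-((4-methoxybenzyl)oxy)ethyl]pent-2-enoate
Conditions: second-generation Grubbs catalyst RuCl2(H2IMes)(PCy3)(=CHPh) (5 mol %), CH2Cl2, 40 °C
Reagents that add atoms: none
Why: Ring-closing metathesis between the vinyl group and the 1,1-disubstituted acrylate closes the butenolide (C7=C11) with loss of ethylene; the trisubstituted enoate does not take part, the allylic bromide is tolerated, and C6 is unaffected.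

Step 12
Reactants: 20 the bromomethyl butenolide
Product: 21 methyl (2E)-5-[(2R,3R)-3-[(2S)-4-(bromomethyl)-5-oxo-2,5-dihydrofuran-2-yl]-2-methyloxiran-2-yl]-2-[(1R)-1-((tert-butyldimethylsilyl)oxy)-2-hydroxyethyl]pent-2-enoate
Conditions: DDQ, CH2Cl2/pH 7 phosphate buffer (10:1), 0 °C
Reagents that add atoms: none
Why: Oxidative PMB ether cleavage (hydride abstraction, hydrolysis of the oxocarbenium ion) proceeds under neutral conditions that leave the allylic bromide, epoxide, base-sensitive butenolide and silyl ether intact; 21 is used at once to forestall lactonization of the C8 hydroxyl onto the C14 ester.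

Step 13
Reactants: 21 the primary alcohol
Product: 22 methyl (2E)-5-[(2R,3R)-3-[(2S)-4-(bromomethyl)-5-oxo-2,5-dihydrofuran-2-yl]-2-methyloxiran-2-yl]-2-[(1R)-1-((tert-butyldimethylsilyl)oxy)-2-oxoethyl]pent-2-enoate
Conditions: Dess–Martin periodinane, NaHCO3, CH2Cl2, 0 °C to rt; crude aldehyde used directly
Reagents that add atoms: none
Why: Dess–Martin oxidation under buffered, non-basic conditions should give the α-silyloxy aldehyde without epimerization at C9 or migration of the C1=C10 double bond.

Step 14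
Reactants: 22 the bromo aldehyde
Product: 24 methyl (1(10)E,4R,5R,6S,7R,8R,9R)-9-((tert-butyldimethylsilyl)oxy)-4,5-epoxy-8-hydroxygermacra-1(10),11(13)-dien-12,6-olid-14-oate, via allylchromium species 23 (not isolated)
Conditions: CrCl2 (10 equiv), THF, 4 Å MS, rt; 22 added by syringe pump over 12 h to 0.002 M; then water
Reagents that add atoms: none
Why: Two equivalents of divalent chromium insert into the allylic C13–Br bond to give the trivalent allylchromium 23, which adds through its γ-carbon C7 to the tethered C8 aldehyde in a six-membered chair transition state, so that C7–C8 forms while the double bond moves from C7=C11 to C11=C13 and the α-methylene lactone appears in the same event. The closest known reaction type is the intramolecular Nozaki–Hiyama (Barbier-type) allylation used to close ten-membered germacranolide and larger cembranoid carbocycles, together with the intermolecular allylation of aldehydes by 3-(bromomethyl)butenolides. The ten-membered carbocycle is closed in a 10-exo-trig mode at the aldehyde carbon, with SE2′ transposition on the nucleophile, the epoxide and lactone rings being already in place. C7 is controlled by C6, because the aldehyde should approach the butenolide face opposite to the epoxide-bearing C6 substituent and so give the trans-fused lactone (7R); C8 is controlled by the chair transition state, in which the (E)-allyl geometry fixed by the butenolide ring and an equatorial C9 substituent on the aldehyde lead to the 7,8-anti relationship (8R). The step needs γ- over α-attack (secured by the cyclic transition state), ring closure over oligomerization (high dilution and the turn imposed by the C1=C10 alkene, which holds C2 and C9 cis), and chemoselectivity for the C–Br bond (divalent chromium should leave the epoxide, both esters and the silyl ether untouched). The existing C9 center is expected to play a minor role against these two controls.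

Step 15
Reactants: 24 the macrocyclic alcohol
Product: 25 methyl (1(10)E,4R,5R,6S,7S,8R,9R)-9-((tert-butyldimethylsilyl)oxy)-4,5-epoxy-8-(methacryloyloxy)germacra-1(10),11(13)-dien-12,6-olid-14-oate
Conditions: methacrylic anhydride, Et3N, DMAP (10 mol %), CH2Cl2, 0 °C
Reagents that add atoms: methacrylic anhydride, CC(=C)C(=O)OC(=O)C(C)=C
Why: DMAP-catalyzed acylation of the C8 alcohol with retention; short reaction time at 0 °C limits base-induced lactone migration to O8.

Step 16
Reactants: 25 the silyl ether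
Product: 26 methyl (1(10)E,4R,5R,6S,7R,8R,9R)-4,5-epoxy-9-hydroxy-8-(methacryloyloxy)germacra-1(10),11(13)-dien-12,6-olid-14-oate
Conditions: HF·pyridine, pyridine, THF, 0 °C to rt
Reagents that add atoms: none
Why: Fluoride-mediated desilylation under buffered, weakly acidic conditions should spare the epoxide and avoid the base-promoted 8-to-9 acyl migration that fluoride salts would cause.

Step 17
Reactants: 26 the C9 alcohol
Product: 27 the target, methyl (1(10)E,4R,5R,6S,7R,8R,9R)-9-acetoxy-4,5-epoxy-8-(methacryloyloxy)germacra-1(10),11(13)-dien-12,6-olid-14-oate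
Conditions: Ac2O, pyridine, DMAP (cat.), CH2Cl2, 0 °C
Reagents that add atoms: acetic anhydride, CC(=O)OC(C)=O
Why: Fast DMAP-catalyzed acetylation of the allylic C9 alcohol with retention, outpacing acyl migration.

**Compound list**

1 | geranyl acetate, (E)-3,7-dimethylocta-2,6-dien-1-yl acetate | CC(C)=CCC/C(C)=C/COC(C)=O | starting material
2 | (E)-5-(5,5-dimethyl-1,2,4-trioxolan-3-yl)-3-methylpent-2-en-1-yl acetate (secondary ozonide) | CC(=O)OC/C=C(C)/CCC1OOC(C)(C)O1 | intermediate
3 | (E)-3-methyl-6-oxohex-2-en-1-yl acetate | CC(=O)OC/C=C(C)/CCC=O | intermediate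
4 | 2-((4-methoxybenzyl)oxy)acetaldehyde | O=CCOCc1ccc(OC)cc1 | starting material
5 | 1-methoxy-1-(trimethylsilyloxy)ethene | C=C(OC)O[Si](C)(C)C | starting material
6 | methyl (R)-4-((4-methoxybenzyl)oxy)-3-((trimethylsilyl)oxy)butanoate | COC(=O)C[C@@H](O[Si](C)(C)C)COCc1ccc(OC)cc1 | intermediate
7 | methyl (R)-3-hydroxy-4-((4-methoxybenzyl)oxy)butanoate | COC(=O)C[C@@H](O)COCc1ccc(OC)cc1 | intermediate
8 | methyl (R)-3-((tert-butyldimethylsilyl)oxy)-4-((4-methoxybenzyl)oxy)butanoate | COC(=O)C[C@@H](O[Si](C)(C)C(C)(C)C)COCc1ccc(OC)cc1 | intermediate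
9 | lithium enolate of 8 | COC(O[Li])=C[C@@H](O[Si](C)(C)C(C)(C)C)COCc1ccc(OC)cc1 | intermediate
10 | methyl (6E)-8-acetoxy-2-[(1R)-1-((tert-butyldimethylsilyl)oxy)-2-((4-methoxybenzyl)oxy)ethyl]-3-hydroxy-6-methyloct-6-enoate (mixture at C2, C3) | COC(=O)C(C(O)CC/C(C)=C/COC(C)=O)[C@@H](O[Si](C)(C)C(C)(C)C)COCc1ccc(OC)cc1 | intermediate
11 | 3-O-methanesulfonate of 10 | COC(=O)C(C(OS(C)(=O)=O)CC/C(C)=C/COC(C)=O)[C@@H](O[Si](C)(C)C(C)(C)C)COCc1ccc(OC)cc1 | intermediate
12 | methyl (2E,6E)-8-acetoxy-2-[(1R)-1-((tert-butyldimethylsilyl)oxy)-2-((4-methoxybenzyl)oxy)ethyl]-6-methylocta-2,6-dienoate | CC(=O)OC/C=C(C)/CC/C=C(/C(=O)OC)[C@@H](O[Si](C)(C)C(C)(C)C)COCc1ccc(OC)cc1 | intermediate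
13 | methyl (2E,6E)-2-[(1R)-1-((tert-butyldimethylsilyl)oxy)-2-((4-methoxybenzyl)oxy)ethyl]-8-hydroxy-6-methylocta-2,6-dienoate | OC/C=C(C)/CC/C=C(/C(=O)OC)[C@@H](O[Si](C)(C)C(C)(C)C)COCc1ccc(OC)cc1 | intermediate
14 | methyl (2E,6E)-2-[(1R)-1-((tert-butyldimethylsilyl)oxy)-2-((4-methoxybenzyl)oxy)ethyl]-6-methyl-8-oxoocta-2,6-dienoate | O=C/C=C(C)/CC/C=C(/C(=O)OC)[C@@H](O[Si](C)(C)C(C)(C)C)COCc1ccc(OC)cc1 | intermediate
15 | methyl (2E,6E,8S)-2-[(1R)-1-((tert-butyldimethylsilyl)oxy)-2-((4-methoxybenzyl)oxy)ethyl]-8-hydroxy-6-methyldeca-2,6,9-trienoate | C=C[C@H](O)/C=C(C)/CC/C=C(/C(=O)OC)[C@@H](O[Si](C)(C)C(C)(C)C)COCc1ccc(OC)cc1 | intermediate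
16 | methyl (2E)-2-[(1R)-1-((tert-butyldimethylsilyl)oxy)-2-((4-methoxybenzyl)oxy)ethyl]-5-[(2R,3R)-3-[(1S)-1-hydroxyprop-2-en-1-yl]-2-methyloxiran-2-yl]pent-2-enoate | C=C[C@H](O)[C@H]1O[C@]1(C)CC/C=C(/C(=O)OC)[C@@H](O[Si](C)(C)C(C)(C)C)COCc1ccc(OC)cc1 | intermediate
17 | 2-(bromomethyl)acrylic acid | C=C(CBr)C(=O)O | starting material
18 | O-(2-(bromomethyl)acryloyl)-N,N′-diisopropylisourea | C=C(CBr)C(=O)OC(=NC(C)C)NC(C)C | intermediate
19 | 2-(bromomethyl)acrylate ester of 16 at O6 | C=C[C@H](OC(=O)C(=C)CBr)[C@H]1O[C@]1(C)CC/C=C(/C(=O)OC)[C@@H](O[Si](C)(C)C(C)(C)C)COCc2ccc(OC)cc2 | intermediate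
20 | methyl (2E)-5-[(2R,3R)-3-[(2S)-4-(bromomethyl)-5-oxo-2,5-dihydrofuran-2-yl]-2-methyloxiran-2-yl]-2-[(1R)-1-((tert-butyldimethylsilyl)oxy)-2-((4-methoxybenzyl)oxy)ethyl]pent-2-enoate | BrCC1=C[C@H](OC1=O)[C@H]2O[C@]2(C)CC/C=C(/C(=O)OC)[C@@H](O[Si](C)(C)C(C)(C)C)COCc3ccc(OC)cc3 | intermediate
21 | methyl (2E)-5-[(2R,3R)-3-[(2S)-4-(bromomethyl)-5-oxo-2,5-dihydrofuran-2-yl]-2-methyloxiran-2-yl]-2-[(1R)-1-((tert-butyldimethylsilyl)oxy)-2-hydroxyethyl]pent-2-enoate | BrCC1=C[C@H](OC1=O)[C@H]2O[C@]2(C)CC/C=C(/C(=O)OC)[C@@H](O[Si](C)(C)C(C)(C)C)CO | intermediate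
22 | methyl (2E)-5-[(2R,3R)-3-[(2S)-4-(bromomethyl)-5-oxo-2,5-dihydrofuran-2-yl]-2-methyloxiran-2-yl]-2-[(1R)-1-((tert-butyldimethylsilyl)oxy)-2-oxoethyl]pent-2-enoate | BrCC1=C[C@H](OC1=O)[C@H]2O[C@]2(C)CC/C=C(/C(=O)OC)[C@@H](O[Si](C)(C)C(C)(C)C)C=O | intermediate
23 | allylchromium dichloride derived from 22 (C13–CrCl2, trivalent chromium, solvent ligands omitted) | Cl[Cr](Cl)CC1=C[C@H](OC1=O)[C@H]2O[C@]2(C)CC/C=C(/C(=O)OC)[C@@H](O[Si](C)(C)C(C)(C)C)C=O | intermediate
24 | methyl (1(10)E,4R,5R,6S,7R,8R,9R)-9-((tert-butyldimethylsilyl)oxy)-4,5-epoxy-8-hydroxygermacra-1(10),11(13)-dien-12,6-olid-14-oate | O[C@@H]1[C@H]2C(=C)C(=O)O[C@@H]2[C@H]2O[C@]2(C)CC/C=C(/C(=O)OC)[C@H]1O[Si](C)(C)C(C)(C)C | intermediate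
25 | methyl (1(10)E,4R,5R,6S,7S,8R,9R)-9-((tert-butyldimethylsilyl)oxy)-4,5-epoxy-8-(methacryloyloxy)germacra-1(10),11(13)-dien-12,6-olid-14-oate | C=C(C)C(=O)O[C@@H]1[C@H]2C(=C)C(=O)O[C@@H]2[C@H]2O[C@]2(C)CC/C=C(/C(=O)OC)[C@H]1O[Si](C)(C)C(C)(C)C | intermediate
26 | methyl (1(10)E,4R,5R,6S,7R,8R,9R)-4,5-epoxy-9-hydroxy-8-(methacryloyloxy)germacra-1(10),11(13)-dien-12,6-olid-14-oate | C=C(C)C(=O)O[C@@H]1[C@H]2C(=C)C(=O)O[C@@H]2[C@H]2O[C@]2(C)CC/C=C(/C(=O)OC)[C@H]1O | intermediate
27 | methyl (1(10)E,4R,5R,6S,7R,8R,9R)-9-acetoxy-4,5-epoxy-8-(methacryloyloxy)germacra-1(10),11(13)-dien-12,6-olid-14-oate | C=C(C)C(=O)O[C@@H]1[C@H]2C(=C)C(=O)O[C@@H]2[C@H]2O[C@]2(C)CC/C=C(/C(=O)OC)[C@H]1OC(C)=O | target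

**Step count and risks**

Total step count: 17. Longest linear sequence: 16 steps (steps 2 to 17, from 4 and 5); 15 steps from geranyl acetate.

Most likely to fail:

1. Step 14. The ring closure may show poor facial selectivity at the aldehyde carbon, so that the C8 epimer forms in quantity, and intermolecular coupling may compete. The fallback sets out from 22 and comes back at 25. The same chromium-mediated closure is run, and if it delivers mainly the C8 epimer, methyl (1(10)E,4R,5R,6S,7R,8S,9R)-9-((tert-butyldimethylsilyl)oxy)-4,5-epoxy-8-hydroxygermacra-1(10),11(13)-dien-12,6-olid-14-oate F1, this alcohol is esterified with methacrylic acid under Mitsunobu conditions (PPh3, diisopropyl azodicarboxylate, toluene, 0 °C). The methacrylate is then installed with inversion at C8 instead of retention, and 25 results.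

2. Step 5. The E1cB elimination may give incomplete control of the C1=C10 geometry, with the (Z)-enoate as a contaminant. The fallback sets out from 8 and 3 and comes back at 12, and builds the alkene by cross metathesis instead of elimination. Enolate 9 is trapped with monomeric formaldehyde to give methyl (3R)-3-((tert-butyldimethylsilyl)oxy)-2-(hydroxymethyl)-4-((4-methoxybenzyl)oxy)butanoate F2. Mesylation gives its methanesulfonate F3, and DBU eliminates it to methyl 2-[(1R)-1-((tert-butyldimethylsilyl)oxy)-2-((4-methoxybenzyl)oxy)ethyl]acrylate F4, where no geometry is at stake. Aldehyde 3 is methylenated (Ph3P=CH2 from Ph3PCH3Br and KOtBu, THF, 0 °C) to (E)-3-methylhepta-2,6-dien-1-yl acetate F5. Cross metathesis of F4 with excess F5 (second-generation Hoveyda–Grubbs catalyst RuCl2(H2IMes)(=CH-C6H4-2-OiPr), CH2Cl2, 40 °C) should give 12 under thermodynamic control, as in cross metathesis of methacrylates.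

3. Step 8. Enantiofacial control in the vinyl transfer to the enal may be insufficient; because C9 is remote, this would show up as inseparable diastereomers downstream. The fallback sets out from 13 and comes back at 16, and reverses the order of stereocontrol. Sharpless asymmetric epoxidation of 13 (Ti(OiPr)4, D-(−)-diethyl tartrate, tBuOOH, 4 Å MS, CH2Cl2, −20 °C) sets C4 and C5 by reagent control and gives methyl (2E)-2-[(1R)-1-((tert-butyldimethylsilyl)oxy)-2-((4-methoxybenzyl)oxy)ethyl]-5-[(2R,3R)-3-(hydroxymethyl)-2-methyloxiran-2-yl]pent-2-enoate F6. Dess–Martin oxidation gives methyl (2E)-2-[(1R)-1-((tert-butyldimethylsilyl)oxy)-2-((4-methoxybenzyl)oxy)ethyl]-5-[(2R,3S)-3-formyl-2-methyloxiran-2-yl]pent-2-enoate F7. Chelation-controlled addition of CH2=CHMgBr (MgBr2·OEt2, CH2Cl2, −78 °C, aldehyde and epoxide oxygens bound to magnesium) should then give the threo alcohol 16, with any C6 epimer removed by chromatography.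

**Further compounds**

F1 | step 14 | methyl (1(10)E,4R,5R,6S,7R,8S,9R)-9-((tert-butyldimethylsilyl)oxy)-4,5-epoxy-8-hydroxygermacra-1(10),11(13)-dien-12,6-olid-14-oate | O[C@H]1[C@H]2C(=C)C(=O)O[C@@H]2[C@H]2O[C@]2(C)CC/C=C(/C(=O)OC)[C@H]1O[Si](C)(C)C(C)(C)C
F2 | step 5 | methyl (3R)-3-((tert-butyldimethylsilyl)oxy)-2-(hydroxymethyl)-4-((4-methoxybenzyl)oxy)butanoate | COC(=O)C(CO)[C@@H](O[Si](C)(C)C(C)(C)C)COCc1ccc(OC)cc1
F3 | step 5 | methyl (3R)-3-((tert-butyldimethylsilyl)oxy)-4-((4-methoxybenzyl)oxy)-2-(((methylsulfonyl)oxy)methyl)butanoate | COC(=O)C(COS(C)(=O)=O)[C@@H](O[Si](C)(C)C(C)(C)C)COCc1ccc(OC)cc1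
F4 | step 5 | methyl 2-[(1R)-1-((tert-butyldimethylsilyl)oxy)-2-((4-methoxybenzyl)oxy)ethyl]acrylate | C=C(C(=O)OC)[C@@H](O[Si](C)(C)C(C)(C)C)COCc1ccc(OC)cc1
F5 | step 5 | (E)-3-methylhepta-2,6-dien-1-yl acetate | C=CCC/C(C)=C/COC(C)=O
F6 | step 8 | methyl (2E)-2-[(1R)-1-((tert-butyldimethylsilyl)oxy)-2-((4-methoxybenzyl)oxy)ethyl]-5-[(2R,3R)-3-(hydroxymethyl)-2-methyloxiran-2-yl]pent-2-enoate | OC[C@H]1O[C@]1(C)CC/C=C(/C(=O)OC)[C@@H](O[Si](C)(C)C(C)(C)C)COCc1ccc(OC)cc1
F7 | step 8 | methyl (2E)-2-[(1R)-1-((tert-butyldimethylsilyl)oxy)-2-((4-methoxybenzyl)oxy)ethyl]-5-[(2R,3S)-3-formyl-2-methyloxiran-2-yl]pent-2-enoate | O=C[C@H]1O[C@]1(C)CC/C=C(/C(=O)OC)[C@@H](O[Si](C)(C)C(C)(C)C)COCc1ccc(OC)cc1
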